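Retrosynthetic cuts: first the depside ester bond C7(=O)–O–C4' between rings A and B. Then two ring bonds in each arene (C1'–C2' and C5'–C6' in ring B, C1–C2 and C5–C6 in ring A). Last, the alkyne–CO2Bn bond and the propargyl–C(thioacetal) bond of the shared side-chain piece.
Enabling feature: in ring B the neighbours C1' (CO2H) and C6' (2-oxoheptyl) are the two carbons of an alkynoate, and C2'(OMe)–C3'–C4'(O)–C5' is a 1,3-dioxygenated butadiene. C2' enters as a dimethyl ketene acetal and C4' as a silyl enol ether, so the ortho oxygen arrives methylated and the para oxygen arrives as the only free OH.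
Forward order: hexanal is masked as a dithiane, propargylated and carboxylated to one alkynoate 10. Alkynoate 10 closes ring B with diene 14 and ring A with diene 20. The ring A acid then acylates the ring B phenol, both ketones are unmasked, and the two benzyl groups are hydrogenolysed last.
Stereochemistry: the target (C30H38O9) has no stereocentre, stereoaxis or configured double bond, so only one stereoisomer exists and nothing has to be set.

Key step: step 7

Remark: the ketene acetal geometry of 19 and 20 and the transient stereocentre of 21 disappear on aromatisation. They are drawn without descriptors.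

Step 1
Reactants: 1 hexanal; 2 propane-1,3-dithiol
Product: 3 2-pentyl-1,3-dithiane
Conditions: BF3·OEt2 (cat.), CH2Cl2, 0 °C → rt
Reagents that add atoms: none
Why: Lewis-acid-catalysed thioacetalisation of an unhindered aldehyde is reliable and provides both the ketone mask and the acyl-anion handle.

Step 2
Reactants: 3 2-pentyl-1,3-dithiane; 4 3-bromo-1-(trimethylsilyl)prop-1-yne
Product: 6 trimethyl[3-(2-pentyl-1,3-dithian-2-yl)prop-1-yn-1-yl]silane, via 2-lithio-2-pentyl-1,3-dithiane 5 (not isolated)
Conditions: n-BuLi, THF, −30 °C, 2 h; then 4, −78 °C → rt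
Reagents that add atoms: none
Why: In this Corey–Seebach umpolung alkylation the soft 2-lithiodithiane displaces the primary propargylic bromide by SN2, while the silyl cap removes the acidic alkyne proton and blocks SN2' attack.

Step 3
Reactants: 6 trimethyl[3-(2-pentyl-1,3-dithian-2-yl)prop-1-yn-1-yl]silane
Product: 7 2-pentyl-2-(prop-2-yn-1-yl)-1,3-dithiane
Conditions: K2CO3 (cat.), MeOH, rt
Reagents that add atoms: none
Why: Carbonate-catalysed methanolysis of the alkynyl–silicon bond (protodesilylation) is mild, and the thioacetal is inert to base.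

Step 4
Reactants: 7 2-pentyl-2-(prop-2-yn-1-yl)-1,3-dithiane; 8 benzyl chloroformate
Product: 10 benzyl 4-(2-pentyl-1,3-dithian-2-yl)but-2-ynoate, via lithium acetylide of 7 9 (not isolated)
Conditions: n-BuLi, THF, −78 °C; then 8, −78 → 0 °C
Reagents that add atoms: none
Why: C-acylation of a lithium acetylide with a chloroformate is the standard alkynoate synthesis, and the 2,2-disubstituted dithiane has no competing acidic site.

Step 5
Reactants: 11 1,1-dimethoxyethene; 12 acetyl chloride
Product: 13 4,4-dimethoxybut-3-en-2-one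
Conditions: Et3N, Et2O, 0 °C → rt
Reagents that add atoms: none
Why: C-acylation of the electron-rich ketene acetal by the acid chloride, with the amine taking up HCl, should give the push–pull enone.

Step 6
Reactants: 13 4,4-dimethoxybut-3-en-2-one
Product: 14 1,1-dimethoxy-3-(trimethylsilyloxy)buta-1,3-diene
Conditions: TMSCl, Et3N, ZnCl2 (cat.), toluene, 40 °C; distilled and kept dry
Reagents that add atoms: chlorotrimethylsilane, C[Si](C)(C)Cl
Why: Soft enolisation and O-silylation of the methyl ketone, the only enolisable position, is the usual route to 2-silyloxydienes.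

Step 7
Reactants: 10 benzyl 4-(2-pentyl-1,3-dithian-2-yl)but-2-ynoate; 14 1,1-dimethoxy-3-(trimethylsilyloxy)buta-1,3-diene
Product: 17 benzyl 4-hydroxy-2-methoxy-6-[(2-pentyl-1,3-dithian-2-yl)methyl]benzoate, via cyclohexa-1,4-diene cycloadduct 15 (not isolated), via aryl trimethylsilyl ether 16 (not isolated)
Conditions: 14 (2.5 equiv), toluene, 120 °C, sealed tube; then 1 M HCl, THF, rt
Reagents that add atoms: none
Why: The three oxygen donors of 14 place the largest HOMO coefficient on its terminal CH2 and the ester of 10 makes the β-alkyne carbon the electrophilic end, so in a normal-demand, concerted but strongly asynchronous Diels–Alder reaction the C5'–C6' bond leads and the ketene acetal carbon then bonds to the α-carbon (C1'–C2'). Ring B closes in this single intermolecular (4+2) event as the six-membered carbocycle 15, four ring atoms coming from the diene and two from the alkyne. At 120 °C adduct 15 should lose methanol by 1,4-elimination across C2'/C5' to give arene 16, and the dilute acid then cleaves the aryl silyl ether to 17 and destroys surplus diene. The closest known reaction type is the Diels–Alder/aromatisation of 1,1-dialkoxy-3-silyloxybutadienes with β-alkyl acetylenic esters, which gives 2-alkoxy-4-hydroxy-6-alkylbenzoates. No stereocentre is formed (C2' of 15 carries two identical methoxy groups), so only the orientation matters, and it is secured by the matched polarisation of the two partners. The thioacetal and the benzyl ester are spectators, and any thermal drift of 10 towards its allenic isomer would lead to the same arene.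

Step 8
Reactants: 18 methyl (E)-3-methoxybut-2-enoate
Product: 20 1,3-dimethoxy-1-(trimethylsilyloxy)buta-1,3-diene, via lithium dienolate of 18 19 (not isolated)
Conditions: LDA, THF, −78 °C; then TMSCl, −78 °C → rt; distilled
Reagents that add atoms: chlorotrimethylsilane, C[Si](C)(C)Cl
Why: Kinetic γ-deprotonation of the β-methoxy enoate followed by O-silylation of the extended enolate is the established preparation of this mixed silyl ketene acetal diene.

Step 9
Reactants: 10 benzyl 4-(2-pentyl-1,3-dithian-2-yl)but-2-ynoate; 20 1,3-dimethoxy-1-(trimethylsilyloxy)buta-1,3-diene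
Product: 23 benzyl 2-hydroxy-4-methoxy-6-[(2-pentyl-1,3-dithian-2-yl)methyl]benzoate, via cyclohexa-1,4-diene cycloadduct 21 (not isolated), via aryl trimethylsilyl ether 22 (not isolated)
Conditions: 20 (2.5 equiv), toluene, 120 °C, sealed tube; then 1 M HCl, THF, rt
Reagents that add atoms: none
Why: This is the same polarity-matched Diels–Alder/aromatisation as in step 7, but the mixed acetal carbon now loses methanol and then its silyl group, so the ortho oxygen should emerge as the chelated phenol while the para oxygen keeps its methyl group.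

Step 10
Reactants: 23 benzyl 2-hydroxy-4-methoxy-6-[(2-pentyl-1,3-dithian-2-yl)methyl]benzoate
Product: 24 benzyl 2-(benzyloxy)-4-methoxy-6-[(2-pentyl-1,3-dithian-2-yl)methyl]benzoate
Conditions: BnBr, K2CO3, DMF, 60 °C
Reagents that add atoms: benzyl bromide, BrCc1ccccc1
Why: Williamson etherification in warm DMF overcomes the chelation of the ortho phenol, and the phenoxide reacts far faster than the thioacetal sulfur.

Step 11
Reactants: 24 benzyl 2-(benzyloxy)-4-methoxy-6-[(2-pentyl-1,3-dithian-2-yl)methyl]benzoate
Product: 26 2-(benzyloxy)-4-methoxy-6-[(2-pentyl-1,3-dithian-2-yl)methyl]benzoic acid, via potassium carboxylate 25 (not isolated)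
Conditions: KOH, DMSO/H2O (4:1), 90 °C; then 1 M HCl, 0 °C
Reagents that add atoms: potassium hydroxide, [K+].[OH-]
Why: Saponification of a doubly ortho-substituted benzoate with poorly solvated hydroxide in hot aqueous DMSO is the standard answer to the steric hindrance, and aryl ethers and the thioacetal are inert to it.

Step 12
Reactants: 26 2-(benzyloxy)-4-methoxy-6-[(2-pentyl-1,3-dithian-2-yl)methyl]benzoic acid; 17 benzyl 4-hydroxy-2-methoxy-6-[(2-pentyl-1,3-dithian-2-yl)methyl]benzoate
Product: 27 benzyl 4-({2-(benzyloxy)-4-methoxy-6-[(2-pentyl-1,3-dithian-2-yl)methyl]benzoyl}oxy)-2-methoxy-6-[(2-pentyl-1,3-dithian-2-yl)methyl]benzoate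
Conditions: DCC, DMAP (0.3 equiv), CH2Cl2, 0 °C → rt
Reagents that add atoms: none
Why: Steglich esterification should join the fragments because the single free hydroxyl of 17 (C4'–OH, flanked by two CH) is unhindered and the masked ketone of 26 cannot lactonise onto the activated carboxyl.

Step 13
Reactants: 27 bis-dithiane depside benzyl ester
Product: 28 benzyl 4-{[2-(benzyloxy)-4-methoxy-6-(2-oxoheptyl)benzoyl]oxy}-2-methoxy-6-(2-oxoheptyl)benzoate
Conditions: MeI (excess), CaCO3, MeCN/H2O (9:1), 45 °C, dark
Reagents that add atoms: water, O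
Why: In this alkylative thioacetal hydrolysis S-methylation makes each dithiane a leaving group and water traps the thionium ion, and the non-oxidising, carbonate-buffered medium spares the electron-rich arenes, the benzyl groups and the aryl ester.

Step 14
Reactants: 28 benzyl 4-{[2-(benzyloxy)-4-methoxy-6-(2-oxoheptyl)benzoyl]oxy}-2-methoxy-6-(2-oxoheptyl)benzoate
Product: 29 4-{[2-hydroxy-4-methoxy-6-(2-oxoheptyl)benzoyl]oxy}-2-methoxy-6-(2-oxoheptyl)benzoic acid (target)
Conditions: H2 (1 atm), 10% Pd/C, EtOAc, rt; chromatographed 28 free of sulfur residues; work-up without acid or heat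
Reagents that add atoms: none
Why: Catalytic hydrogenolysis removes the benzyl ester and the aryl benzyl ether together once all sulfur has left the molecule, and the ketones and the depside ester are not touched at 1 atm in an aprotic solvent.

Compound list
1 | hexanal | CCCCCC=O | starting material
2 | propane-1,3-dithiol | SCCCS | starting material
3 | 2-pentyl-1,3-dithiane | CCCCCC1SCCCS1 | intermediate
4 | 3-bromo-1-(trimethylsilyl)prop-1-yne | C[Si](C)(C)C#CCBr | starting material
5 | 2-lithio-2-pentyl-1,3-dithiane (not isolated) | [Li]C1(CCCCC)SCCCS1 | intermediate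
6 | trimethyl[3-(2-pentyl-1,3-dithian-2-yl)prop-1-yn-1-yl]silane | CCCCCC1(CC#C[Si](C)(C)C)SCCCS1 | intermediate
7 | 2-pentyl-2-(prop-2-yn-1-yl)-1,3-dithiane | CCCCCC1(CC#C)SCCCS1 | intermediate
8 | benzyl chloroformate | O=C(Cl)OCc1ccccc1 | starting material
9 | lithium acetylide of 7 (not isolated) | [Li]C#CCC1(CCCCC)SCCCS1 | intermediate
10 | benzyl 4-(2-pentyl-1,3-dithian-2-yl)but-2-ynoate | CCCCCC1(CC#CC(=O)OCc2ccccc2)SCCCS1 | intermediate
11 | 1,1-dimethoxyethene | C=C(OC)OC | starting material
12 | acetyl chloride | CC(=O)Cl | starting material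
13 | 4,4-dimethoxybut-3-en-2-one | CC(=O)C=C(OC)OC | intermediate
14 | 1,1-dimethoxy-3-(trimethylsilyloxy)buta-1,3-diene | C=C(O[Si](C)(C)C)C=C(OC)OC | intermediate
15 | benzyl 6,6-dimethoxy-2-[(2-pentyl-1,3-dithian-2-yl)methyl]-4-(trimethylsilyloxy)cyclohexa-1,4-diene-1-carboxylate (not isolated) | CCCCCC1(CC2=C(C(=O)OCc3ccccc3)C(OC)(OC)C=C(O[Si](C)(C)C)C2)SCCCS1 | intermediate
16 | benzyl 2-methoxy-6-[(2-pentyl-1,3-dithian-2-yl)methyl]-4-(trimethylsilyloxy)benzoate (not isolated) | CCCCCC1(Cc2cc(O[Si](C)(C)C)cc(OC)c2C(=O)OCc2ccccc2)SCCCS1 | intermediate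
17 | benzyl 4-hydroxy-2-methoxy-6-[(2-pentyl-1,3-dithian-2-yl)methyl]benzoate | CCCCCC1(Cc2cc(O)cc(OC)c2C(=O)OCc2ccccc2)SCCCS1 | intermediate
18 | methyl (E)-3-methoxybut-2-enoate | COC(=O)/C=C(/OC)C | starting material
19 | lithium dienolate of 18 (not isolated) | [Li]OC(OC)=CC(=C)OC | intermediate
20 | 1,3-dimethoxy-1-(trimethylsilyloxy)buta-1,3-diene | C=C(OC)C=C(OC)O[Si](C)(C)C | intermediate
21 | benzyl 4,6-dimethoxy-2-[(2-pentyl-1,3-dithian-2-yl)methyl]-6-(trimethylsilyloxy)cyclohexa-1,4-diene-1-carboxylate (racemic, not isolated) | CCCCCC1(CC2=C(C(=O)OCc3ccccc3)C(OC)(O[Si](C)(C)C)C=C(OC)C2)SCCCS1 | intermediate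
22 | benzyl 4-methoxy-2-[(2-pentyl-1,3-dithian-2-yl)methyl]-6-(trimethylsilyloxy)benzoate (not isolated) | CCCCCC1(Cc2cc(OC)cc(O[Si](C)(C)C)c2C(=O)OCc2ccccc2)SCCCS1 | intermediate
23 | benzyl 2-hydroxy-4-methoxy-6-[(2-pentyl-1,3-dithian-2-yl)methyl]benzoate | CCCCCC1(Cc2cc(OC)cc(O)c2C(=O)OCc2ccccc2)SCCCS1 | intermediate
24 | benzyl 2-(benzyloxy)-4-methoxy-6-[(2-pentyl-1,3-dithian-2-yl)methyl]benzoate | CCCCCC1(Cc2cc(OC)cc(OCc3ccccc3)c2C(=O)OCc2ccccc2)SCCCS1 | intermediate
25 | potassium 2-(benzyloxy)-4-methoxy-6-[(2-pentyl-1,3-dithian-2-yl)methyl]benzoate (not isolated) | CCCCCC1(Cc2cc(OC)cc(OCc3ccccc3)c2C(=O)[O-])SCCCS1.[K+] | intermediate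
26 | 2-(benzyloxy)-4-methoxy-6-[(2-pentyl-1,3-dithian-2-yl)methyl]benzoic acid | CCCCCC1(Cc2cc(OC)cc(OCc3ccccc3)c2C(=O)O)SCCCS1 | intermediate
27 | benzyl 4-({2-(benzyloxy)-4-methoxy-6-[(2-pentyl-1,3-dithian-2-yl)methyl]benzoyl}oxy)-2-methoxy-6-[(2-pentyl-1,3-dithian-2-yl)methyl]benzoate | CCCCCC1(Cc2cc(OC)cc(OCc3ccccc3)c2C(=O)Oc2cc(CC3(CCCCC)SCCCS3)c(C(=O)OCc3ccccc3)c(OC)c2)SCCCS1 | intermediate
28 | benzyl 4-{[2-(benzyloxy)-4-methoxy-6-(2-oxoheptyl)benzoyl]oxy}-2-methoxy-6-(2-oxoheptyl)benzoate | CCCCCC(=O)Cc1cc(OC)cc(OCc2ccccc2)c1C(=O)Oc1cc(CC(=O)CCCCC)c(C(=O)OCc2ccccc2)c(OC)c1 | intermediate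
29 | 4-{[2-hydroxy-4-methoxy-6-(2-oxoheptyl)benzoyl]oxy}-2-methoxy-6-(2-oxoheptyl)benzoic acid (CNP0177576.0, achiral) | CCCCCC(=O)Cc1cc(OC)cc(O)c1C(=O)Oc1cc(CC(=O)CCCCC)c(C(=O)O)c(OC)c1 | target

Total step count: 14. Longest linear sequence: 10 (steps 1–4 and 9–14).

Steps most likely to fail

Step 7. The β-alkyne carbon is shielded by the neopentyl-like CH2–thioacetal unit. The cycloaddition may therefore be slow enough for thermal decay of the diene, and its protolysis by the liberated methanol, to outrun bond formation.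
The fallback sets out from 10 and returns at 17.
- Treating 10 with LDA in THF at −78 °C and quenching cold with acetic acid should protonate the cumulenolate at the α-carbon. This gives benzyl 4-(2-pentyl-1,3-dithian-2-yl)buta-2,3-dienoate F1 (racemic). Further drift to a 2,4-dienoate is impossible because the next carbon is quaternary.
- The α,β-double bond of an allenoate is a more reactive dienophile, and one of its faces carries only hydrogen. Diene 14 should therefore add at 60–80 °C in the same orientation to give benzyl 2,2-dimethoxy-6-[(2-pentyl-1,3-dithian-2-yl)methylidene]-4-(trimethylsilyloxy)cyclohex-3-ene-1-carboxylate F2 (racemic).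
- Loss of methanol and a prototropic shift of the exocyclic double bond lead to 16. The acid work-up of step 7 then gives 17.

Step 9. Aromatisation may partition between loss of methanol and loss of silanol from the mixed acetal carbon, which would blur the hydroxy/methoxy pattern. The more hydrolysis-prone diene may also be consumed before it adds.
The fallback sets out from 17 and returns at 24. It derives ring A from the ring B arene by moving the methyl group.
- MeI and K2CO3 in acetone at rt should give benzyl 2,4-dimethoxy-6-[(2-pentyl-1,3-dithian-2-yl)methyl]benzoate F3.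
- BCl3 (3 equiv) in CH2Cl2 from −78 to 0 °C should remove only the methyl group on the oxygen chelated to the carbonyl, and the benzyl ester with it. This gives 2-hydroxy-4-methoxy-6-[(2-pentyl-1,3-dithian-2-yl)methyl]benzoic acid F4.
- Double benzylation of F4 with BnBr (2.5 equiv) and K2CO3 in DMF delivers 24.

Step 13. S-alkylation of two hindered thioacetals may need long heating. During that time the liberated ring A ketone can enolise and attack the depside carbonyl, which would transfer the acyl group and release the ring B phenol.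
The fallback sets out from 17 and returns at 28. It moves half of the unmasking ahead of the coupling and uses a fast thiophilic metal.
- Hg(ClO4)2 and CaCO3 in THF/H2O at 0 °C should convert 17 into benzyl 4-hydroxy-2-methoxy-6-(2-oxoheptyl)benzoate F5.
- Steglich coupling of F5 with 26 gives benzyl 4-({2-(benzyloxy)-4-methoxy-6-[(2-pentyl-1,3-dithian-2-yl)methyl]benzoyl}oxy)-2-methoxy-6-(2-oxoheptyl)benzoate F6. The ring A ketone stays masked here so that the activated acid cannot form an enol lactone.
- A single short exposure of F6 to Hg(ClO4)2 and CaCO3 at 0 °C gives 28.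

Further compounds
F1 | step 7 | benzyl 4-(2-pentyl-1,3-dithian-2-yl)buta-2,3-dienoate (racemic allene) | CCCCCC1(C=C=CC(=O)OCc2ccccc2)SCCCS1
F2 | step 7 | benzyl 2,2-dimethoxy-6-[(2-pentyl-1,3-dithian-2-yl)methylidene]-4-(trimethylsilyloxy)cyclohex-3-ene-1-carboxylate (racemic, alkene geometry undefined) | CCCCCC1(C=C2CC(O[Si](C)(C)C)=CC(OC)(OC)C2C(=O)OCc2ccccc2)SCCCS1
F3 | step 9 | benzyl 2,4-dimethoxy-6-[(2-pentyl-1,3-dithian-2-yl)methyl]benzoate | CCCCCC1(Cc2cc(OC)cc(OC)c2C(=O)OCc2ccccc2)SCCCS1
F4 | step 9 | 2-hydroxy-4-methoxy-6-[(2-pentyl-1,3-dithian-2-yl)methyl]benzoic acid | CCCCCC1(Cc2cc(OC)cc(O)c2C(=O)O)SCCCS1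
F5 | step 13 | benzyl 4-hydroxy-2-methoxy-6-(2-oxoheptyl)benzoate | CCCCCC(=O)Cc1cc(O)cc(OC)c1C(=O)OCc1ccccc1
F6 | step 13 | benzyl 4-({2-(benzyloxy)-4-methoxy-6-[(2-pentyl-1,3-dithian-2-yl)methyl]benzoyl}oxy)-2-methoxy-6-(2-oxoheptyl)benzoate | CCCCCC1(Cc2cc(OC)cc(OCc3ccccc3)c2C(=O)Oc2cc(CC(=O)CCCCC)c(C(=O)OCc3ccccc3)c(OC)c2)SCCCS1
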